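**Assumption:** Kanzonol L has no stereocentres (the chromene C2 carries two identical methyls), so it is achiral and "single enantiomer" has no content here. The 4'-OH is free and the chromene oxygen sits on C2'.

**Retrosynthesis**
1. Kanzonol L comes from debenzylation of the 4'-OBn chromene-isoflavone. The 2,2-dimethylchromene is formed by prenal annulation on the 2'-OH and C3' of the B ring. A 4'-OBn group blocks the alternative "linear" annulation, and the A-ring carbons are already blocked by the prenyls.
2. The 6,8-diprenyl A ring comes from double C-prenylation of a 5,7-dihydroxyisoflavone.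
3. The pyranone ring is closed by formylative cyclisation of a 2'-hydroxy deoxybenzoin.
4. The deoxybenzoin comes from Friedel–Crafts acylation of phloroglucinol with 6-benzyloxy-2-coumaranone. The lactone is a temporary mask that differentiates the 2-OH from the 4-OH of 2,4-dihydroxyphenylacetic acid.

Ring-forming order: temporary lactone, then pyranone (C ring), then two C-prenylations, then the chromene ring.

---

**Step 1**
Reactants: 1 (2,4-dihydroxyphenylacetic acid)
Product: 2 (6-hydroxybenzofuran-2(3H)-one)
Conditions: p-TsOH (5 mol%), toluene, reflux, Dean–Stark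
Reagents that add atoms: none
Why: Acid-catalysed intramolecular esterification of the 2-OH onto the acid gives the five-membered lactone. This leaves only the 4-OH (lactone C6-OH) free, which guarantees later regiospecific protection.

**Step 2**
Reactants: 2 (6-hydroxybenzofuran-2(3H)-one), 3 (benzyl bromide)
Product: 4 (6-(benzyloxy)benzofuran-2(3H)-one)
Conditions: BnBr (1.1 equiv), K2CO3, acetone, reflux
Reagents that add atoms: benzyl bromide, BrCc1ccccc1
Why: Williamson O-benzylation of the only free phenol.

**Step 3**
Reactants: 4 (6-benzyloxy-2-coumaranone), 5 (phloroglucinol)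
Product: 6 (2-(4-benzyloxy-2-hydroxyphenyl)-1-(2,4,6-trihydroxyphenyl)ethanone)
Conditions: BF3·OEt2, 80 °C
Reagents that add atoms: none (phloroglucinol is the listed reactant; BF3 is only the Lewis acid)
Why: The aryl-ester lactone is an activated acyl donor. BF3 promotes Friedel–Crafts C-acylation of the very nucleophilic phloroglucinol, and the ring oxygen leaves as the free 2-OH, giving the deoxybenzoin directly.

**Step 4**
Reactants: 6 (deoxybenzoin)
Product: 7 (3-(4-benzyloxy-2-hydroxyphenyl)-5,7-dihydroxychromen-4-one)
Conditions: BF3·OEt2, DMF, MsCl, 50→80 °C; H2O work-up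
Reagents that add atoms: DMF, CN(C)C=O, which supplies C2 of the chromone (MsCl, CS(=O)(=O)Cl, only activates)
Why: A Vilsmeier-type C-formylation at the α-CH2, followed by cyclodehydration onto the A-ring 6'-OH, builds the γ-pyranone (the standard deoxybenzoin-to-isoflavone closure).

**Step 5**
Reactants: 7 (isoflavone), 8 (prenyl bromide)
Product: 9 (6,8-diprenyl-5,7-dihydroxy-3-(4-benzyloxy-2-hydroxyphenyl)chromen-4-one)
Conditions: prenyl bromide (2.3 equiv), KOH (2.5 equiv), MeOH/H2O, 0 °C→rt
Reagents that add atoms: prenyl bromide, CC(C)=CCBr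
Why: With limited base, the acidic 7-OH (pKa ~7) is the main phenolate, while the chelated 5-OH and the 2'-OH stay protonated. The protic medium favours C- over O-alkylation at the ortho C6 and C8 (SN2 C-prenylation of the phloroglucinol-type A ring).

**Step 6**
Reactants: 9 (diprenyl isoflavone), 10 (3-methylbut-2-enal, prenal)
Product: 11 (4'-O-benzyl-chromene isoflavone)
Conditions: prenal (3 equiv), pyridine, 120 °C, sealed tube
Reagents that add atoms: prenal, CC(C)=CC=O
Why: Phenoxide ortho-condensation with the enal (Knoevenagel-type) gives an o-quinone methide, which undergoes 6π-oxa-electrocyclisation (the classical 2,2-dimethyl-2H-chromene synthesis). C3' is the only free carbon ortho to the 2'-OH, since C1' is substituted. The 4'-OBn cannot cyclise, and A-ring C6 and C8 are blocked, so the chromene forms only at C2'/C3'. No stereocentre is formed.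

**Step 7**
Reactants: 11
Product: 12 (Kanzonol L)
Conditions: BCl3 (CH2Cl2), pentamethylbenzene, CH2Cl2, −78 °C, 30 min; then MeOH quench
Reagents that add atoms: none
Why: Lewis-acid benzyl-ether cleavage at low temperature. Pentamethylbenzene traps the benzyl cation, which spares the prenyl alkenes and the chromene. This releases the free 4'-OH.

---

**Compound list**

| # | Name | SMILES | Role |
|---|---|---|---|
| 1 | 2,4-Dihydroxyphenylacetic acid | OC(=O)Cc1ccc(O)cc1O | starting material |
| 2 | 6-Hydroxybenzofuran-2(3H)-one | O=C1Cc2ccc(O)cc2O1 | intermediate |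
| 3 | Benzyl bromide | BrCc1ccccc1 | starting material |
| 4 | 6-(Benzyloxy)benzofuran-2(3H)-one | O=C1Cc2ccc(OCc3ccccc3)cc2O1 | intermediate |
| 5 | Phloroglucinol | Oc1cc(O)cc(O)c1 | starting material |
| 6 | 2-(4-Benzyloxy-2-hydroxyphenyl)-1-(2,4,6-trihydroxyphenyl)ethanone | O=C(Cc1ccc(OCc2ccccc2)cc1O)c1c(O)cc(O)cc1O | intermediate |
| 7 | 3-(4-Benzyloxy-2-hydroxyphenyl)-5,7-dihydroxychromen-4-one | O=c1c(-c2ccc(OCc3ccccc3)cc2O)coc2cc(O)cc(O)c12 | intermediate |
| 8 | Prenyl bromide | CC(C)=CCBr | starting material |
| 9 | 3-(4-Benzyloxy-2-hydroxyphenyl)-5,7-dihydroxy-6,8-diprenylchromen-4-one | CC(C)=CCc1c(O)c(CC=C(C)C)c2occ(-c3ccc(OCc4ccccc4)cc3O)c(=O)c2c1O | intermediate |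
| 10 | 3-Methylbut-2-enal (prenal) | CC(C)=CC=O | starting material |
| 11 | 4'-O-Benzyl-chromene isoflavone | CC(C)=CCc1c(O)c(CC=C(C)C)c2occ(-c3ccc(OCc5ccccc5)c4C=CC(C)(C)Oc34)c(=O)c2c1O | intermediate |
| 12 | Kanzonol L (achiral, no stereocentres) | CC(C)=CCc1c(O)c(CC=C(C)C)c2occ(-c3ccc(O)c4c3OC(C)(C)C=C4)c(=O)c2c1O | target |

**Total steps:** 7. **Longest linear sequence:** 7 (1→2→4→6→7→9→11→12).

**Three steps most likely to fail**
1. **Step 5 (diprenylation).**
   - Risks: mono/di mixtures, O-prenylation, hydroxide opening of the chromone, and C3'-prenylation via the 2'-OH.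
   - Fallback: build the A ring first. Diprenylate 2,4,6-trihydroxyacetophenone, convert it to the 3-iodochromone (enaminone, then I2), and Suzuki-couple it with the 4-OBn chromene-aryl boronate.
2. **Step 6 (chromene annulation).**
   - Risks: low conversion at the hindered C3' and prenal oligomerisation.
   - Fallback: build the chromene on the B-ring fragment before coupling. Use 2-bromo-5-benzyloxyphenol, O-alkylate with 3-chloro-3-methylbut-1-yne, then Au-catalysed cycloisomerisation, then Miyaura borylation and Suzuki coupling.
3. **Step 7 (debenzylation).**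
   - Risks: BCl3 can open or polymerise the chromene and add to the prenyl alkenes.
   - Fallback: carry a 4'-O-allyl group instead (from allyl bromide in step 2) and remove it with Pd(PPh3)4/K2CO3/MeOH at rt. Step 3 would then use a milder Lewis acid such as Sc(OTf)3 or In(OTf)3 in place of BF3.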